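**The question.** Which set-up leaves you with the most target at the end, and how much in each? Here is what is asked and what you have to go on.

* the set-up with the highest amount of target at the outlet or at the end, in percent of the substrate put in ("none" if the first two lie within 2 percentage points) (south-west / south-east / east / north-east / none)
* amount of target at the outlet or at the end, in percent of the substrate put in, south-west
* amount of target at the outlet or at the end, in percent of the substrate put in, south-east
* amount of target at the outlet or at the end, in percent of the substrate put in, east
* amount of target at the outlet or at the end, in percent of the substrate put in, north-east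

| flask | substrate | reagent | remark | time |
|---|---|---|---|---|
| Friday's | 0.50 M | 0.50 M | run made earlier |  |
| Wednesday's | 0.50 M | 0.34 M | run made earlier |  |
| Tuesday's | 0.50 M | 0.75 M | run made earlier |  |
| south-west | 0.50 M | 0.500 M | everything together in a closed stirred flask, run for 40 min | 40 min |
| south-east | 0.50 M | 0.500 M (fed, over 32.0 min) | a stirred flask in which reagent is dosed at a steady rate over 32.0 min without added volume, worked up at 40 min | 40 min |
| east | 0.50 M | 0.500 M | one stirred flow tank at steady state, fed with the mixture as stated, mean residence time 40 min |  |
| north-east | 0.50 M (fed, over 32.0 min) | 0.500 M | a stirred flask in which substrate is dosed at a steady rate over 32.0 min without added volume, worked up at 40 min | 40 min |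

- Friday's (time / min: target / %): 5.00: 18.4; 10.0: 29.9; 15.0: 32.8; 20.0: 37.8; 25.0: 39.9
- Wednesday's (time / min: target / %): 2.50: 8.0; 5.00: 13.9; 10.0: 20.7; 15.0: 24.5; 30.0: 33.1
- Tuesday's (time / min: target / %): 3.00: 19.3; 8.00: 34.3; 15.0: 43.8; 25.0: 51.8; 30.0: 51.4

(scatter of a reading: 1 percentage point)

- the stated concentrations are those of everything mixed, before any reaction; amounts are the same in each set-up
- steps that have been proposed: substrate + reagent -> target; substrate -> decomposition product; reagent + target -> over-reaction product; reagent <-> dormant form
- the feed brings no volume worth counting
- the earlier runs were made in a closed, stirred flask

**Main step first.** Take Friday's closed flask, where substrate and reagent are charged level, and suppose that the main step runs by itself, one substrate meeting one reagent. Target divided by unreacted substrate then grows in step with time. The first reading, 18.4% at 5.00 min, puts that ratio at 1.80 by 40 min, so Friday's flask would hold 64.3% target.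

**One more loss.** The same reckoning gives 53.0% at 25.0 min, but Friday's reading there is 39.9%, lower. So the main step as supposed does not describe Friday's flask. Go to logarithms and take the curve as it stands. Between 10.0 min and 25.0 min, Friday's target readings rise 0.315 of a power of ten per power of ten of time. Extended to 40 min, this gives 46.3% for south-west, well under the main-step figure.

**The rest.** Now compare Tuesday's and Wednesday's last readings, both at 30.0 min. Powers of ten of target gained per power of ten of reagent give the reagent leverage, an apparent order in reagent: 0.556. It stands below proportion. In south-east the reagent dosed so far averages 0.300 M over the run, so my figure for south-east is 34.8%, behind south-west. I commit no number for north-east or the tank.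

**The forecast.** It names south-west, with 43% for south-west, 29% for south-east, 35% for the east tank and 40% for north-east. Its ground for south-east, which it puts below my figure, is this: “Dosing reagent leaves substrate waiting at low reagent”.

**The result.** South-west gives the most target, 46.5%; south-east gives 38.8%, east 34.1% and north-east 30.0%. The forecast's order of the two fed flasks is reversed.

    substrate + reagent → target, rate k1*[substrate]^1.5*[reagent] (k = 0.00274 L¹·⁵ mol⁻¹·⁵ s⁻¹)
    substrate → decomposition product (k = 2.05 × 10⁻⁷ s⁻¹)
    reagent + target → over-reaction product (k = 2.47 × 10⁻⁴ L mol⁻¹ s⁻¹)
    reagent ⇌ dormant form (K = 1.25, k = 9.90 × 10⁻⁴ s⁻¹)

**The neighbour.** From south-west's 46.5%, the leverage gives south-east 35.0%, under its actual 38.8%. Now take north-east's neighbour, charged with 0.85 M reagent and otherwise held. For that neighbour, the factor 1.70 raised to 0.556 lifts 30.0% to 40.3%. That neighbour gives 42.2%, with 54.6% of its substrate still there.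

Readings and results were generated by integration for substances that don't exist; noise was put on by code.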